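**Retrosynthetic overview**
1. The last bonds made are the C3–O acyl bond (esterification with (2E,4E)-octa-2,4-dienoic acid) and the N/O deprotections. This leads back to an N-protected cis-decahydroquinolin-3-ol that already carries the whole C5 side chain.
2. Key disconnection: C4a–C8a and C5–C6 are formed in one intramolecular Diels–Alder reaction of an acyclic triene. The (E)-N-dienyl carbamate C8a=C8–C7=C6 and the (Z)-alkene C4a=C5 are joined by the tether N1–C2–C3–C4.
3. Enabling feature: on the carbocycle (C4a, C5, C6, C7, C8, C8a) the three contiguous substituents N1 at C8a, C4 at C4a and C1′ at C5 lie on one face, and N1 and C4 are linked through C2–C3 of the piperidine ring. This all-cis triad is the imprint of an (E)-1-aminodiene meeting a (Z)-alkene endo.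
4. Ring order: there is no ring before the key step. The shared bond C4a–C8a closes the piperidine ring, and the carbocycle, which also needs C5–C6, is the last ring to be completed, in the same operation.
5. The triene comes from an L-alanine unit (C2; C3 by chelate-controlled reduction), a phosphonium salt from (R)-2-propyloxirane (C5′; Z-Wittig for C4a=C5) and crotonaldehyde (C6–C8a).

Key step: step 11

Assumption: Boc-L-alanine N-methoxy-N-methylamide, (R)-2-propyloxirane and (2E,4E)-octa-2,4-dienoic acid are taken as commercial single isomers; all intermediates use the decahydroquinoline numbering of the target (N1, C2–C8a, side chain C1′–C8′).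

**Step 1**
Reactants: 1 Boc-L-alanine N-methoxy-N-methylamide; 2 allylmagnesium bromide
Product: 3 tert-butyl N-[(2S)-3-oxohex-5-en-2-yl]carbamate
Conditions: 2 (2.5 equiv), THF, −78 → −20 °C; cold aq KHSO4
Reagents that add atoms: none
Why: Weinreb ketone synthesis, in which the chelated tetrahedral adduct stops at the ketone stage and the cold acidic quench should keep the alkene out of conjugation and the L-alanine centre C2 intact.

**Step 2**
Reactants: 3 tert-butyl N-[(2S)-3-oxohex-5-en-2-yl]carbamate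
Product: 4 tert-butyl N-[(2S,3R)-3-hydroxyhex-5-en-2-yl]carbamate
Conditions: LiAlH(OtBu)3, EtOH, −78 °C
Reagents that add atoms: none
Why: Chelation-controlled (Cram chelate) hydride reduction of an N-carbamoyl α-amino ketone, in which hydride should attack from the side of the C2–H and set C3 as R (anti amino alcohol).

**Step 3**
Reactants: 4 tert-butyl N-[(2S,3R)-3-hydroxyhex-5-en-2-yl]carbamate
Product: 5 tert-butyl N-[(2S,3R)-3-(benzyloxy)hex-5-en-2-yl]carbamate
Conditions: 2-benzyloxy-1-methylpyridinium triflate, MgO, PhCF3, 83 °C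
Reagents that add atoms: 2-benzyloxy-1-methylpyridinium trifluoromethanesulfonate, C[n+]1ccccc1OCc1ccccc1.[O-]S(=O)(=O)C(F)(F)F
Why: Neutral O-benzylation by benzyl transfer from the pyridinium salt leaves the carbamate N–H protonated, so N-benzylation and oxazolidinone formation should not interfere and no stereocentre is touched.

**Step 4**
Reactants: 5 tert-butyl N-[(2S,3R)-3-(benzyloxy)hex-5-en-2-yl]carbamate
Product: 7 tert-butyl N-[(2S,3R)-3-(benzyloxy)-5-oxopentan-2-yl]carbamate, via secondary ozonide 6 (not isolated)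
Conditions: O3, CH2Cl2, −78 °C; then PPh3, −78 °C → rt
Reagents that add atoms: ozone, [O-][O+]=O
Why: Ozonolysis with reductive work-up cleaves only the terminal alkene and makes C4a the aldehyde carbon without touching C2 or C3.

**Step 5**
Reactants: 8 1-bromo-4-chlorobutane; 9 (R)-2-propyloxirane
Product: 11 (R)-9-chlorononan-4-ol, via 4-chlorobutylmagnesium bromide 10 (not isolated)
Conditions: Mg, THF, 30 °C; then CuI (10 mol %), 9, THF, −30 → 0 °C; aq NH4Cl
Reagents that add atoms: none
Why: Copper-catalysed Grignard opening of a terminal epoxide at its CH2 end (SN2) leaves the C5′–O bond unbroken, so the R configuration of the epoxide becomes C5′, and the alkyl chloride is inert under these conditions.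

**Step 6**
Reactants: 11 (R)-9-chlorononan-4-ol
Product: 12 (R)-tert-butyl[(9-chlorononan-4-yl)oxy]dimethylsilane
Conditions: TBSCl, imidazole, DMF, rt
Reagents that add atoms: tert-butyldimethylsilyl chloride, CC(C)(C)[Si](C)(C)Cl
Why: Imidazole-promoted silyl ether formation masks the C5′ hydroxyl with retention, since only the O–H bond reacts.

**Step 7**
Reactants: 12 (R)-tert-butyl[(9-chlorononan-4-yl)oxy]dimethylsilane
Product: 14 [(6R)-6-(tert-butyldimethylsilyloxy)nonyl]triphenylphosphonium iodide, via alkyl iodide 13 (not isolated)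
Conditions: NaI, PPh3, MeCN, reflux
Reagents that add atoms: sodium iodide, [Na+].[I-]; triphenylphosphine, c1ccc(cc1)P(c1ccccc1)c1ccccc1
Why: Finkelstein exchange followed by SN2 quaternisation of PPh3 at the primary carbon (future C5) is remote from C5′ and compatible with the silyl ether.

**Step 8**
Reactants: 14 [(6R)-6-(tert-butyldimethylsilyloxy)nonyl]triphenylphosphonium iodide; 7 tert-butyl N-[(2S,3R)-3-(benzyloxy)-5-oxopentan-2-yl]carbamate
Product: 16 tert-butyl N-[(2S,3R,5Z,11R)-3-(benzyloxy)-11-(tert-butyldimethylsilyloxy)tetradec-5-en-2-yl]carbamate, via phosphonium ylide 15 (not isolated)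
Conditions: 14 (2.2 equiv), NaHMDS (2.1 equiv), THF, 0 °C; then 7, −78 °C → rt
Reagents that add atoms: none
Why: Wittig olefination with a non-stabilised ylide under lithium-free kinetic control should give the Z alkene C4a=C5, with the excess ylide covering the acidic carbamate N–H.

**Step 9**
Reactants: 16 tert-butyl N-[(2S,3R,5Z,11R)-3-(benzyloxy)-11-(tert-butyldimethylsilyloxy)tetradec-5-en-2-yl]carbamate
Product: 17 (2S,3R,5Z,11R)-3-(benzyloxy)-11-(tert-butyldimethylsilyloxy)tetradec-5-en-2-amine
Conditions: TFA/CH2Cl2 (1:4), 0 °C, short contact; aq NaHCO3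
Reagents that add atoms: none
Why: Acidolytic carbamate cleavage (loss of the tert-butyl cation, then decarboxylation) under anhydrous conditions at 0 °C should spare the secondary silyl ether, the benzyl ether and the Z alkene.

**Step 10**
Reactants: 17 (2S,3R,5Z,11R)-3-(benzyloxy)-11-(tert-butyldimethylsilyloxy)tetradec-5-en-2-amine; 18 (E)-but-2-enal
Product: 20 benzyl N-[(1E)-buta-1,3-dien-1-yl]-N-[(2S,3R,5Z,11R)-3-(benzyloxy)-11-(tert-butyldimethylsilyloxy)tetradec-5-en-2-yl]carbamate, via crotonaldimine 19 (not isolated)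
Conditions: 18, MgSO4, CH2Cl2, 0 °C; filter, concentrate; then CbzCl, PhNEt2, toluene, 0 °C → rt
Reagents that add atoms: benzyl chloroformate, O=C(Cl)OCc1ccccc1
Why: Imine condensation, then N-acylation and γ-deprotonation of the α,β-unsaturated N-acyliminium ion (dienamide synthesis from enal imines), should give the E-configured 1-(acylamino)butadiene without touching C2.

**Step 11**
Reactants: 20 benzyl N-[(1E)-buta-1,3-dien-1-yl]-N-[(2S,3R,5Z,11R)-3-(benzyloxy)-11-(tert-butyldimethylsilyloxy)tetradec-5-en-2-yl]carbamate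
Product: 21 benzyl (2S,3R,4aS,5S,8aR)-3-(benzyloxy)-5-[(5R)-5-(tert-butyldimethylsilyloxy)octyl]-2-methyl-3,4,4a,5,6,8a-hexahydroquinoline-1(2H)-carboxylate
Conditions: toluene (0.01 M), N,O-bis(trimethylsilyl)acetamide (BSA), BHT, sealed tube, 210 °C
Reagents that add atoms: none
Why: Thermal, concerted and suprafacial [4+2] cycloaddition (intramolecular Diels–Alder reaction) of the electron-rich (E)-1-(acylamino)diene C8a=C8–C7=C6 with the tethered unactivated (Z)-alkene C4a=C5; the closest known reaction type is the thermal intramolecular Diels–Alder reaction of N-alkenyl-N-(buta-1,3-dienyl)carbamates, an established entry to cis-fused octahydroquinolines. The carbocycle is the cycloaddition ring itself (new bonds C4a–C8a and C5–C6, new alkene C7=C8), and the piperidine is the tether ring closed in the fused mode by the shared bond C4a–C8a over the four-atom tether N1–C2–C3–C4, so the carbocycle is complete only when C5–C6 is made. C8a is controlled by C2: A(1,3) strain with the planar carbamate forces the C2 methyl group, and with it the anti C3 benzyloxy group, into pseudoaxial positions of the chair-like tether, so the alkene should reach only the diene face that puts H8a cis to H2. C4a follows from the transition state with tether carbon C4 endo to the diene, which gives the cis ring fusion typical of this substrate class, and C5 follows from the Z geometry, which is transferred suprafacially and keeps C1′ cis to C4. The step needs facial selectivity, endo over exo (cis over trans fusion) and one regiochemistry; the first is secured by the C2/C3 pair, the second by the conformational demand of the carbamate-bearing tether, and the third by the tether length, which excludes the bridged mode. The silyl ether, benzyl ether and benzyl carbamate should be inert at this temperature, and BSA and BHT suppress acid- and radical-induced loss of the dienyl carbamate.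

**Step 12**
Reactants: 21 benzyl (2S,3R,4aS,5S,8aR)-3-(benzyloxy)-5-[(5R)-5-(tert-butyldimethylsilyloxy)octyl]-2-methyl-3,4,4a,5,6,8a-hexahydroquinoline-1(2H)-carboxylate
Product: 23 tert-butyl (2S,3R,4aS,5S,8aR)-5-[(5R)-5-(tert-butyldimethylsilyloxy)octyl]-3-hydroxy-2-methyloctahydroquinoline-1(2H)-carboxylate, via amino alcohol 22 (not isolated)
Conditions: H2 (1 atm), Pd(OH)2/C, EtOAc/EtOH, rt; filter; then Boc2O, Et3N, CH2Cl2, 40 °C
Reagents that add atoms: di-tert-butyl dicarbonate, CC(C)(C)OC(=O)OC(=O)OC(C)(C)C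
Why: Heterogeneous hydrogenation saturates C7=C8 and hydrogenolyses the benzyl carbamate and benzyl ether in one operation, and Boc2O without an acylation catalyst should then take the amine in preference to the C3 hydroxyl, with no stereocentre created or broken.

**Step 13**
Reactants: 23 tert-butyl (2S,3R,4aS,5S,8aR)-5-[(5R)-5-(tert-butyldimethylsilyloxy)octyl]-3-hydroxy-2-methyloctahydroquinoline-1(2H)-carboxylate; 24 (2E,4E)-octa-2,4-dienoic acid
Product: 26 tert-butyl (2S,3R,4aS,5S,8aR)-5-[(5R)-5-(tert-butyldimethylsilyloxy)octyl]-2-methyl-3-[(2E,4E)-octa-2,4-dienoyloxy]octahydroquinoline-1(2H)-carboxylate, via mixed anhydride 25 (not isolated)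
Conditions: 24, 2,4,6-trichlorobenzoyl chloride, Et3N, toluene, rt; then 23, DMAP, rt → 40 °C
Reagents that add atoms: none
Why: Yamaguchi esterification is strong enough for the hindered axial C3 hydroxyl, keeps C3 (the C–O bond is not broken) and should leave the E,E-diene geometry unchanged.

**Step 14**
Reactants: 26 tert-butyl (2S,3R,4aS,5S,8aR)-5-[(5R)-5-(tert-butyldimethylsilyloxy)octyl]-2-methyl-3-[(2E,4E)-octa-2,4-dienoyloxy]octahydroquinoline-1(2H)-carboxylate
Product: 27 lepadin H
Conditions: TFA/CH2Cl2/H2O (5:5:1), 0 °C → rt; aq NaHCO3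
Reagents that add atoms: none
Why: Aqueous acidolysis removes the Boc group and the secondary silyl ether together, while the hindered conjugated ester and all six stereocentres should be unaffected.

**Compound list**
1 | Boc-L-alanine N-methoxy-N-methylamide | C[C@H](NC(=O)OC(C)(C)C)C(=O)N(C)OC | starting material
2 | allylmagnesium bromide | C=CC[Mg]Br | starting material
3 | tert-butyl N-[(2S)-3-oxohex-5-en-2-yl]carbamate | C[C@H](NC(=O)OC(C)(C)C)C(=O)CC=C | intermediate
4 | tert-butyl N-[(2S,3R)-3-hydroxyhex-5-en-2-yl]carbamate | C[C@H](NC(=O)OC(C)(C)C)[C@H](O)CC=C | intermediate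
5 | tert-butyl N-[(2S,3R)-3-(benzyloxy)hex-5-en-2-yl]carbamate | C[C@H](NC(=O)OC(C)(C)C)[C@H](OCc1ccccc1)CC=C | intermediate
6 | secondary ozonide (1,2,4-trioxolane) of 5, epimers at the ring carbon | C[C@H](NC(=O)OC(C)(C)C)[C@H](OCc1ccccc1)CC2OCOO2 | intermediate
7 | tert-butyl N-[(2S,3R)-3-(benzyloxy)-5-oxopentan-2-yl]carbamate | C[C@H](NC(=O)OC(C)(C)C)[C@H](OCc1ccccc1)CC=O | intermediate
8 | 1-bromo-4-chlorobutane | ClCCCCBr | starting material
9 | (R)-2-propyloxirane | CCC[C@@H]1CO1 | starting material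
10 | 4-chlorobutylmagnesium bromide | ClCCCC[Mg]Br | intermediate
11 | (R)-9-chlorononan-4-ol | ClCCCCC[C@H](O)CCC | intermediate
12 | (R)-tert-butyl[(9-chlorononan-4-yl)oxy]dimethylsilane | ClCCCCC[C@H](O[Si](C)(C)C(C)(C)C)CCC | intermediate
13 | (R)-tert-butyl[(9-iodononan-4-yl)oxy]dimethylsilane | ICCCCC[C@H](O[Si](C)(C)C(C)(C)C)CCC | intermediate
14 | [(6R)-6-(tert-butyldimethylsilyloxy)nonyl]triphenylphosphonium iodide | c1ccccc1[P+](c1ccccc1)(c1ccccc1)CCCCC[C@H](O[Si](C)(C)C(C)(C)C)CCC.[I-] | intermediate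
15 | [(6R)-6-(tert-butyldimethylsilyloxy)nonylidene]triphenylphosphorane | c1ccccc1P(c1ccccc1)(c1ccccc1)=CCCCC[C@H](O[Si](C)(C)C(C)(C)C)CCC | intermediate
16 | tert-butyl N-[(2S,3R,5Z,11R)-3-(benzyloxy)-11-(tert-butyldimethylsilyloxy)tetradec-5-en-2-yl]carbamate | C[C@H](NC(=O)OC(C)(C)C)[C@H](OCc1ccccc1)C/C=C\CCCC[C@H](O[Si](C)(C)C(C)(C)C)CCC | intermediate
17 | (2S,3R,5Z,11R)-3-(benzyloxy)-11-(tert-butyldimethylsilyloxy)tetradec-5-en-2-amine | C[C@H](N)[C@H](OCc1ccccc1)C/C=C\CCCC[C@H](O[Si](C)(C)C(C)(C)C)CCC | intermediate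
18 | (E)-but-2-enal (crotonaldehyde) | C/C=C/C=O | starting material
19 | N-[(E)-but-2-enylidene] imine of 17 | C/C=C/C=N/[C@@H](C)[C@H](OCc1ccccc1)C/C=C\CCCC[C@H](O[Si](C)(C)C(C)(C)C)CCC | intermediate
20 | benzyl N-[(1E)-buta-1,3-dien-1-yl]-N-[(2S,3R,5Z,11R)-3-(benzyloxy)-11-(tert-butyldimethylsilyloxy)tetradec-5-en-2-yl]carbamate | C=C/C=C/N(C(=O)OCc1ccccc1)[C@@H](C)[C@H](OCc1ccccc1)C/C=C\CCCC[C@H](O[Si](C)(C)C(C)(C)C)CCC | intermediate
21 | benzyl (2S,3R,4aS,5S,8aR)-3-(benzyloxy)-5-[(5R)-5-(tert-butyldimethylsilyloxy)octyl]-2-methyl-3,4,4a,5,6,8a-hexahydroquinoline-1(2H)-carboxylate (cis-fused; H2, H4a, H5, H8a and the 3-benzyloxy group on one face) | C(c3ccccc3)O[C@@H]1C[C@H]2[C@@H](CCCC[C@H](O[Si](C)(C)C(C)(C)C)CCC)CC=C[C@H]2N(C(=O)OCc4ccccc4)[C@H]1C | intermediate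
22 | (2S,3R,4aS,5S,8aR)-5-[(5R)-5-(tert-butyldimethylsilyloxy)octyl]-2-methyldecahydroquinolin-3-ol | O[C@@H]1C[C@H]2[C@@H](CCCC[C@H](O[Si](C)(C)C(C)(C)C)CCC)CCC[C@H]2N[C@H]1C | intermediate
23 | tert-butyl (2S,3R,4aS,5S,8aR)-5-[(5R)-5-(tert-butyldimethylsilyloxy)octyl]-3-hydroxy-2-methyloctahydroquinoline-1(2H)-carboxylate | O[C@@H]1C[C@H]2[C@@H](CCCC[C@H](O[Si](C)(C)C(C)(C)C)CCC)CCC[C@H]2N(C(=O)OC(C)(C)C)[C@H]1C | intermediate
24 | (2E,4E)-octa-2,4-dienoic acid | CCC/C=C/C=C/C(=O)O | starting material
25 | (2E,4E)-octa-2,4-dienoic 2,4,6-trichlorobenzoic anhydride | CCC/C=C/C=C/C(=O)OC(=O)c1c(Cl)cc(Cl)cc1Cl | intermediate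
26 | N-Boc-5′-O-TBS-lepadin H | CCC/C=C/C=C/C(=O)O[C@@H]1C[C@H]2[C@@H](CCCC[C@H](O[Si](C)(C)C(C)(C)C)CCC)CCC[C@H]2N(C(=O)OC(C)(C)C)[C@H]1C | intermediate
27 | lepadin H, (2S,3R,4aS,5S,8aR)-5-[(5R)-5-hydroxyoctyl]-2-methyldecahydroquinolin-3-yl (2E,4E)-octa-2,4-dienoate | CCC/C=C/C=C/C(=O)O[C@@H]1C[C@H]2[C@@H](CCCC[C@H](O)CCC)CCC[C@H]2N[C@H]1C | target

Total step count: 14. Longest linear sequence: 11 steps (steps 1–4 and 8–14).

**Steps most likely to fail**

**Step 11.**
- Risk: the unactivated Z alkene may add so slowly that thermal polymerisation of the dienyl carbamate competes. The preference for cis over trans ring fusion may also erode, because C1′ has to travel endo together with the tether.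
- Fallback idea: use an alkyne dienophile, which has no endo/exo question, and set C4a and C5 afterwards by a hydroxyl-directed hydrogenation. It sets out from 7 (with 2 and 9 for a shorter side-chain iodide) and comes back at 23.
- Side-chain iodide: CuI-catalysed opening of 9 with 2 gives (R)-oct-7-en-4-ol F1. Silylation gives its TBS ether F2. Hydroboration–oxidation (9-BBN; H2O2, NaOH) gives (R)-5-(tert-butyldimethylsilyloxy)octan-1-ol F3, and Appel-type iodination (I2, PPh3, imidazole) gives the iodide F4.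
- Alkyne assembly: Ohira–Bestmann homologation of 7 gives the terminal alkyne F5. Its dianion (n-BuLi, THF/DMPU) is alkylated with F4 to give the internal alkyne F6.
- Dienyne carbamate: Boc removal as in step 9 gives the amine F7. Condensation with 18 gives the imine F8, and acylation as in step 10 gives the dienyne carbamate F9.
- Cycloaddition and end game: the thermal intramolecular Diels–Alder reaction of F9 only has to set C8a under the same A(1,3) control and gives the cyclohexa-1,4-diene F10. Hydrogenation over Pd(OH)2/C should remove both benzyl groups and saturate C7=C8 while sparing the tetrasubstituted C4a=C5 bond, giving amino alcohol F11. Boc2O gives the carbamate F12. Hydrogenation with [Ir(cod)(PCy3)(py)]PF6, directed by the homoallylic C3 hydroxyl, should then add both hydrogens to the face of that hydroxyl and give 23.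

**Step 10.**
- Risk: conjugate addition of the amine to the enal, hydrolysis of the imine, incomplete γ-deprotonation of the N-acyliminium ion, or loss of the E geometry may each reduce the amount of usable diene.
- Fallback: build the diene by isomerisation instead of condensation. It sets out from 17 and comes back at 20.
- Sequence: benzyl chloroformate/aq NaHCO3 gives the benzyl carbamate F13. N-alkylation with 1-bromobut-2-yne (NaH, DMF) gives the N-but-2-ynyl carbamate F14. KOtBu-induced propargyl–allenyl isomerisation gives the allenamide F15. An acid-catalysed (camphorsulfonic acid) 1,3-hydrogen shift of the γ-methyl allenamide should then give the E-dienyl carbamate 20.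

**Step 8.**
- Risk: ring–chain tautomerism of the aldehyde with the carbamate N–H may consume ylide, the basic ylide may trigger β-elimination of the benzyloxy group, and Z selectivity may be incomplete.
- Fallback: avoid the aldehyde altogether with a Z-selective cross-metathesis. It sets out from 5 (and 9) and comes back at 16.
- Sequence: CuI-catalysed opening of 9 with pent-4-enylmagnesium bromide gives (R)-dec-9-en-4-ol F16, and silylation gives its TBS ether F17.
- Metathesis: F17 is then crossed with 5 using the cyclometalated Z-selective ruthenium carbene Ru(=CH-C6H4-2-OiPr)(κ2-NO3)(κ2-C,C-L), where L is 1-(adamantan-1-yl)-3-mesitylimidazolidin-2-ylidene metalated at an adamantyl CH. This should give 16 directly.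

**Further compounds**
F1 | step 11 | (R)-oct-7-en-4-ol | C=CCC[C@H](O)CCC
F2 | step 11 | (R)-tert-butyl(oct-7-en-4-yloxy)dimethylsilane | C=CCC[C@H](O[Si](C)(C)C(C)(C)C)CCC
F3 | step 11 | (R)-5-(tert-butyldimethylsilyloxy)octan-1-ol | OCCCC[C@H](O[Si](C)(C)C(C)(C)C)CCC
F4 | step 11 | (R)-tert-butyl[(8-iodooctan-4-yl)oxy]dimethylsilane | ICCCC[C@H](O[Si](C)(C)C(C)(C)C)CCC
F5 | step 11 | tert-butyl N-[(2S,3R)-3-(benzyloxy)hex-5-yn-2-yl]carbamate | C[C@H](NC(=O)OC(C)(C)C)[C@H](OCc1ccccc1)CC#C
F6 | step 11 | tert-butyl N-[(2S,3R,11R)-3-(benzyloxy)-11-(tert-butyldimethylsilyloxy)tetradec-5-yn-2-yl]carbamate | C[C@H](NC(=O)OC(C)(C)C)[C@H](OCc1ccccc1)CC#CCCCC[C@H](O[Si](C)(C)C(C)(C)C)CCC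
F7 | step 11 | (2S,3R,11R)-3-(benzyloxy)-11-(tert-butyldimethylsilyloxy)tetradec-5-yn-2-amine | C[C@H](N)[C@H](OCc1ccccc1)CC#CCCCC[C@H](O[Si](C)(C)C(C)(C)C)CCC
F8 | step 11 | N-[(E)-but-2-enylidene] imine of F7 | C/C=C/C=N/[C@@H](C)[C@H](OCc1ccccc1)CC#CCCCC[C@H](O[Si](C)(C)C(C)(C)C)CCC
F9 | step 11 | benzyl N-[(1E)-buta-1,3-dien-1-yl]-N-[(2S,3R,11R)-3-(benzyloxy)-11-(tert-butyldimethylsilyloxy)tetradec-5-yn-2-yl]carbamate | C=C/C=C/N(C(=O)OCc1ccccc1)[C@@H](C)[C@H](OCc1ccccc1)CC#CCCCC[C@H](O[Si](C)(C)C(C)(C)C)CCC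
F10 | step 11 | benzyl (2S,3R,8aR)-3-(benzyloxy)-5-[(5R)-5-(tert-butyldimethylsilyloxy)octyl]-2-methyl-3,4,6,8a-tetrahydroquinoline-1(2H)-carboxylate | C(c3ccccc3)O[C@@H]1CC2=C(CCCC[C@H](O[Si](C)(C)C(C)(C)C)CCC)CC=C[C@H]2N(C(=O)OCc4ccccc4)[C@H]1C
F11 | step 11 | (2S,3R,8aR)-5-[(5R)-5-(tert-butyldimethylsilyloxy)octyl]-2-methyl-1,2,3,4,6,7,8,8a-octahydroquinolin-3-ol | O[C@@H]1CC2=C(CCCC[C@H](O[Si](C)(C)C(C)(C)C)CCC)CCC[C@H]2N[C@H]1C
F12 | step 11 | tert-butyl (2S,3R,8aR)-5-[(5R)-5-(tert-butyldimethylsilyloxy)octyl]-3-hydroxy-2-methyl-3,4,6,7,8,8a-hexahydroquinoline-1(2H)-carboxylate | O[C@@H]1CC2=C(CCCC[C@H](O[Si](C)(C)C(C)(C)C)CCC)CCC[C@H]2N(C(=O)OC(C)(C)C)[C@H]1C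
F13 | step 10 | benzyl N-[(2S,3R,5Z,11R)-3-(benzyloxy)-11-(tert-butyldimethylsilyloxy)tetradec-5-en-2-yl]carbamate | C[C@H](NC(=O)OCc1ccccc1)[C@H](OCc1ccccc1)C/C=C\CCCC[C@H](O[Si](C)(C)C(C)(C)C)CCC
F14 | step 10 | N-(but-2-yn-1-yl) derivative of F13 | CC#CCN(C(=O)OCc1ccccc1)[C@@H](C)[C@H](OCc1ccccc1)C/C=C\CCCC[C@H](O[Si](C)(C)C(C)(C)C)CCC
F15 | step 10 | N-(buta-1,2-dien-1-yl) allenamide isomer of F14 (both allene epimers) | CC=C=CN(C(=O)OCc1ccccc1)[C@@H](C)[C@H](OCc1ccccc1)C/C=C\CCCC[C@H](O[Si](C)(C)C(C)(C)C)CCC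
F16 | step 8 | (R)-dec-9-en-4-ol | C=CCCCC[C@H](O)CCC
F17 | step 8 | (R)-tert-butyl(dec-9-en-4-yloxy)dimethylsilane | C=CCCCC[C@H](O[Si](C)(C)C(C)(C)C)CCC
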